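**Retrosynthetic overview**
1. Bought pieces: vanillyl alcohol (1), tris(trimethylsilyloxy)ethylene (2, a glycolic acid dianion equivalent) and caffeic acid (3). No ring is formed; both arenes are bought intact.
2. ArCH2–C2 bond (made first, sets C2): 1 is silylated to 4 and ionised to the O-silylated para-quinone methide 5 (arene dearomatised). 2 attacks 5 under a chiral counter-anion and, via 6, gives the S hydroxy acid 7.
3. Carboxyl mask: 7 → allyl ester 8.
4. Ester bond made on the alkyl side (C2–O, not acyl–O): 8 + unprotected 3, SN2 with inversion (S to R) → 9.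
5. Unmasking: 9 → clinopodic acid B (10).

Assumption: 1, 2 and 3 are bought; the sense of induction in step 1 cannot be read from precedent, so the catalyst antipode that gives S-7 is fixed in a first small run and written here as IDPi (a C2-symmetric imidodiphosphorimidate acid from two 3,3'-diaryl-BINOL units, N-triflyl groups).

**Step 1**
Reactants: 1 vanillyl alcohol (4-(hydroxymethyl)-2-methoxyphenol); 2 tris(trimethylsilyloxy)ethylene
Product: 7 (S)-2-hydroxy-3-(4-hydroxy-3-methoxyphenyl)propanoic acid, via bis-silyl ether 4 (not isolated), via silylated quinone methide cation 5 (not isolated), via tris-silyl adduct 6 (not isolated)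
Conditions: HMDS (1.2 equiv), TMSCl (2 mol %), toluene, 60 °C, then evaporate; slow addition to 2 (1.3 equiv) and IDPi (2 mol %, in the antipode that leads to S-7), toluene, −40 °C; then dilute aq HCl, THF, 0 °C
Reagents that add atoms: none
Why: Proposed new method: asymmetric counter-anion-directed silylium catalysis of a Mukaiyama-type benzylation, in which the silylated IDPi ionises the benzylic silyl ether 4 to the O-silylated para-quinone methide 5 (a quinoid oxocarbenium held as a contact ion pair inside the confined chiral anion), the bis-silyl ketene acetal 2 adds to its exocyclic CH2 through one enantioface of its CH(OSiMe3) terminus, which restores the arene and sets C2 as S, and silyl transfer back to the anion closes the cycle; the closest known reactions are IDPi-catalysed additions of bis-silyl ketene acetals to unsubstituted CH2 electrophiles (aminomethylation to free beta-2 amino acids, stereocentre likewise set on the nucleophile) and acid-catalysed benzylation of silyl ketene acetals by para-alkoxybenzyl cations.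

**Step 2**
Reactants: 7 (S)-2-hydroxy-3-(4-hydroxy-3-methoxyphenyl)propanoic acid
Product: 8 allyl (S)-2-hydroxy-3-(4-hydroxy-3-methoxyphenyl)propanoate
Conditions: allyl bromide (1.1 equiv), KHCO3 (1.2 equiv), DMF, 25 °C
Reagents that add atoms: allyl bromide, C=CCBr
Why: Carboxylate O-alkylation (SN2): KHCO3 deprotonates only the carboxylic acid (pKa about 4) and not the phenol (pKa about 10), so allyl bromide gives the ester alone and the stereocentre is not touched.

**Step 3**
Reactants: 8 allyl (S)-2-hydroxy-3-(4-hydroxy-3-methoxyphenyl)propanoate; 3 caffeic acid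
Product: 9 allyl (R)-2-{[(E)-3-(3,4-dihydroxyphenyl)prop-2-enoyl]oxy}-3-(4-hydroxy-3-methoxyphenyl)propanoate
Conditions: PPh3 (1.3 equiv), DIAD (1.3 equiv, added last), THF, 0 °C to 25 °C
Reagents that add atoms: none
Why: Mitsunobu esterification: caffeic acid is the only partner acidic enough to protonate the PPh3–DIAD betaine, so its carboxylate (not a phenol) displaces the phosphonium-activated C2–O bond by SN2 next to the ester carbonyl with inversion, S to R, as known for unprotected phenolic acids and for 3-aryllactates.

**Step 4**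
Reactants: 9 allyl (R)-2-{[(E)-3-(3,4-dihydroxyphenyl)prop-2-enoyl]oxy}-3-(4-hydroxy-3-methoxyphenyl)propanoate
Product: 10 clinopodic acid B, (R)-2-{[(E)-3-(3,4-dihydroxyphenyl)prop-2-enoyl]oxy}-3-(4-hydroxy-3-methoxyphenyl)propanoic acid
Conditions: Pd(PPh3)4 (5 mol %), morpholine (5 equiv), THF, 25 °C, argon; then dilute aq HCl
Reagents that add atoms: none
Why: Tsuji–Trost deallylation: zerovalent palladium ionises only the allyl ester to a pi-allyl complex that morpholine captures, a neutral non-hydrolytic unmasking that leaves the caffeate ester, the E alkene, the free phenols and the C2 stereocentre untouched.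

**Compound list**
1 | vanillyl alcohol, 4-(hydroxymethyl)-2-methoxyphenol | COc1cc(CO)ccc1O | starting material
2 | tris(trimethylsilyloxy)ethylene | C[Si](C)(C)OC=C(O[Si](C)(C)C)O[Si](C)(C)C | starting material
3 | caffeic acid, (E)-3-(3,4-dihydroxyphenyl)prop-2-enoic acid | OC(=O)/C=C/c1ccc(O)c(O)c1 | starting material
4 | trimethyl{[3-methoxy-4-(trimethylsilyloxy)phenyl]methoxy}silane (bis-silyl ether of 1) | COc1cc(CO[Si](C)(C)C)ccc1O[Si](C)(C)C | intermediate
5 | (2-methoxy-4-methylidenecyclohexa-2,5-dien-1-ylidene)(trimethylsilyl)oxonium, the O-silylated para-quinone methide, counter-ion the IDPi anion | COC1=CC(=C)C=CC1=[O+][Si](C)(C)C | intermediate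
6 | trimethylsilyl (S)-3-[3-methoxy-4-(trimethylsilyloxy)phenyl]-2-(trimethylsilyloxy)propanoate | COc1cc(C[C@H](O[Si](C)(C)C)C(=O)O[Si](C)(C)C)ccc1O[Si](C)(C)C | intermediate
7 | (S)-2-hydroxy-3-(4-hydroxy-3-methoxyphenyl)propanoic acid | COc1cc(C[C@H](O)C(=O)O)ccc1O | intermediate
8 | allyl (S)-2-hydroxy-3-(4-hydroxy-3-methoxyphenyl)propanoate | COc1cc(C[C@H](O)C(=O)OCC=C)ccc1O | intermediate
9 | allyl (R)-2-{[(E)-3-(3,4-dihydroxyphenyl)prop-2-enoyl]oxy}-3-(4-hydroxy-3-methoxyphenyl)propanoate | COc1cc(C[C@@H](OC(=O)/C=C/c2ccc(O)c(O)c2)C(=O)OCC=C)ccc1O | intermediate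
10 | clinopodic acid B, (R)-2-{[(E)-3-(3,4-dihydroxyphenyl)prop-2-enoyl]oxy}-3-(4-hydroxy-3-methoxyphenyl)propanoic acid | COc1cc(C[C@@H](OC(=O)/C=C/c2ccc(O)c(O)c2)C(=O)O)ccc1O | target

**Step count and risks**
Total step count: 4 (step 1 is run in one flask: silylation, catalytic C–C coupling, acidic work-up). Longest linear sequence: 4 (1 → 7 → 8 → 9 → 10).

Most likely to fail, first: step 1. The C–C bond formation itself is secure, but the enantioselectivity of the ion-pair alkylation is unproven, and 5 can be lost to Friedel–Crafts oligomerisation. Fallback: setting out from 4, achiral TMSOTf (5 mol %, CH2Cl2, −78 °C) and 2 give the racemic tris-silyl adduct F1, which acidic work-up turns into racemic 2-hydroxy-3-(4-hydroxy-3-methoxyphenyl)propanoic acid F2. Crystallising the 1-phenylethylammonium salt F3 of the S acid (with the enantiomer of the amine found to make that salt the less soluble one) and acidifying returns to the route at 7. Stereocontrol then comes from classical resolution instead of catalysis.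

Second: step 3. Possible failures are phenol alkylation, elimination to the allyl ferulate, or oxidation of the catechol by DIAD. Fallback: setting out from 7, allyl bromide (2.2 equiv) and K2CO3 in DMF give the diallyl hydroxy ester F4, with the guaiacol OH masked as an allyl ether. Tf2O and 2,6-lutidine at −78 °C give the S triflate F5. Caesium caffeate (from 3 and CsHCO3, DMF, −20 °C) displaces triflate by SN2 with inversion to the R diallyl caffeate ester F6. Pd(PPh3)4 and morpholine then remove both allyl groups, so the fallback comes back at 10. This replaces the redox condensation by a two-stage sulfonate activation and carboxylate displacement.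

Third: step 4. Possible failures are allyl transfer to the catechol or palladium binding by the product. Fallback: setting out from 7, tert-butyl 2,2,2-trichloroacetimidate (CH2Cl2/cyclohexane, 25 °C, no added acid) gives the tert-butyl ester F7. The same Mitsunobu coupling with 3 gives the tert-butyl ester of the target F8, and CF3CO2H/CH2Cl2/H2O at 0 °C returns to the route at 10. An acid-labile mask replaces the palladium unmasking.

**Further compounds**
F1 | step 1 | racemic trimethylsilyl 3-[3-methoxy-4-(trimethylsilyloxy)phenyl]-2-(trimethylsilyloxy)propanoate (not isolated) | COc1cc(CC(O[Si](C)(C)C)C(=O)O[Si](C)(C)C)ccc1O[Si](C)(C)C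
F2 | step 1 | racemic 2-hydroxy-3-(4-hydroxy-3-methoxyphenyl)propanoic acid | COc1cc(CC(O)C(=O)O)ccc1O
F3 | step 1 | 1-phenylethylammonium (S)-2-hydroxy-3-(4-hydroxy-3-methoxyphenyl)propanoate (amine stereochemistry not shown) | COc1cc(C[C@H](O)C(=O)[O-])ccc1O.CC([NH3+])c1ccccc1
F4 | step 3 | allyl (S)-3-(4-allyloxy-3-methoxyphenyl)-2-hydroxypropanoate | COc1cc(C[C@H](O)C(=O)OCC=C)ccc1OCC=C
F5 | step 3 | allyl (S)-3-(4-allyloxy-3-methoxyphenyl)-2-(trifluoromethylsulfonyloxy)propanoate | COc1cc(C[C@H](OS(=O)(=O)C(F)(F)F)C(=O)OCC=C)ccc1OCC=C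
F6 | step 3 | allyl (R)-3-(4-allyloxy-3-methoxyphenyl)-2-{[(E)-3-(3,4-dihydroxyphenyl)prop-2-enoyl]oxy}propanoate | COc1cc(C[C@@H](OC(=O)/C=C/c2ccc(O)c(O)c2)C(=O)OCC=C)ccc1OCC=C
F7 | step 4 | tert-butyl (S)-2-hydroxy-3-(4-hydroxy-3-methoxyphenyl)propanoate | COc1cc(C[C@H](O)C(=O)OC(C)(C)C)ccc1O
F8 | step 4 | tert-butyl (R)-2-{[(E)-3-(3,4-dihydroxyphenyl)prop-2-enoyl]oxy}-3-(4-hydroxy-3-methoxyphenyl)propanoate | COc1cc(C[C@@H](OC(=O)/C=C/c2ccc(O)c(O)c2)C(=O)OC(C)(C)C)ccc1O
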